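| flask | substrate | partner | free catalyst | remark | time |
|---|---|---|---|---|---|
| amber | 1 M | 1.1 M | 24 mM | run made earlier |  |
| teal | 1 M | 1.1 M | 88 mM | run made earlier |  |
| blue | 0.58 M | 1.1 M | 20 mM | run made earlier |  |
| Thursday's | 0.30 M | 1.10 M | 20 mM |  | 2.5 min |
| Tuesday's | 1.0 M | 1.10 M | 80 mM |  | 2.5 min |
| Wednesday's | 1.0 M | 1.10 M | 20 mM |  | 2.5 min |
| Saturday's | 0.30 M | 1.10 M | 80 mM |  | 2.5 min |

- amber (time / s: target / %, substrate / %): 12.0: 3.0, 94.2; 40.0: 10.0, 84.8; 60.0: 12.9, 78.9; 120: 19.7, 60.5
- teal (time / s: target / %, substrate / %): 12.0: 11.5, 82.1; 40.0: 34.0, 51.9; 60.0: 46.6, 35.7; 120: 70.2, 11.1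
- blue (time / s: target / %, substrate / %): 10.0: 2.9, 95.5; 20.0: 6.6, 91.3; 50.0: 11.4, 79.9; 120: 19.4, 56.9

(standard deviation of a reading: 0.5 percentage points)

- the earlier runs were read with a standard deviation of 0.5 percentage points

1. the flasks by amount of target, in percent of the substrate charged, highest first, at 2.5 min (Thursday's / Tuesday's / Wednesday's / Saturday's)
2. the amount of target, in percent of the substrate charged of the flask you put first, at 2.5 min
3. the amount of target, in percent of the substrate charged of the flask you put last, at 2.5 min

1. Count turnovers first. I took a flask's demand as c(substrate)/c(free catalyst), the turnovers each catalyst must make to clear the charge. Amber's substrate loss by 120 s gave 0.137 s⁻¹ per catalyst, so at 1.0 M of substrate the turnover budget, the turnovers (turnover number) available in 2.5 min, was 20.6.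

2. One extreme is a budget below demand. Wednesday's demand was 50.0, above the budget, so I expected busy catalyst and 41.1% of its substrate spent. For Thursday's I scaled blue's rate in proportion to substrate, my own assumption, which gave 8.08 turnovers against a demand of 15.0. That spends 53.9%, so I put Thursday's just above Wednesday's, both near amber's 19.7% at 120 s.

3. The other extreme is a budget above demand. Saturday's needed 3.75 turnovers, about 69.6 s of work at the rate per catalyst I had reckoned for Thursday's. Its charge of partner exceeded its charge of substrate by 0.800 M, so I counted on partner standing beside its target after that. Amber's missing share rose 12 points between 60.0 s and 120 s, which I read as a target half-life of 58.4 s. So I expected about 38.5% of Saturday's target to survive.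

4. Tuesday's lay between: its demand of 12.5 stood below the budget, and its charge of partner exceeded its charge of substrate by 0.100 M, less than Saturday's margin. Teal's missing share went from 17.7% at 60.0 s to 18.7% at 120 s, so I put Tuesday's near teal's 70.2% at that last reading, and first.

5. The forecast put Saturday's first, where I had Tuesday's: Saturday's > Tuesday's > Thursday's > Wednesday's, top 75% (66% to 84%), low 20% (17% to 23%), with Saturday's lead hedged: “though its lead over Tuesday's is uncertain”.

6. The flasks gave Tuesday's > Saturday's > Thursday's > Wednesday's, with top 69.5% and low 18.3%. Saturday's reached 98.5% conversion, yet held 30.6% target beside 67.7% over-reaction product. Wednesday's budget left 58.9% of its substrate on my count, and 59.2% stood there.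

    partner + target → over-reaction product (k = 0.0180 L mol⁻¹ s⁻¹)
    catalyst intermediate D → free catalyst + target (k = 1.00 s⁻¹)
    catalyst intermediate C ⇌ catalyst intermediate D (K = 0.600, k = 98.0 s⁻¹)
    partner + free catalyst → catalyst intermediate A (k = 29.0 L mol⁻¹ s⁻¹)
    substrate + catalyst intermediate A → catalyst intermediate B (k = 0.390 L mol⁻¹ s⁻¹)
    catalyst intermediate B ⇌ released group + catalyst intermediate C (K = 1.10 M, k = 0.900 s⁻¹)

7. Wednesday's flask read at 1.5 min has a budget of 12.3 turnovers, which leaves 75.3% of the substrate. The computed flask holds 73.8% substrate and 13.7% target.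

(The runs are calculated on assumed constants.)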